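# Platanetin (25) by Danheiser benzannulation of a bis(siloxy)cyclobutenone with ethoxyacetylene

## Analysis of the target

Platanetin (25) is a flavonol, a 4H-chromen-4-one (rings A and C) that carries an unsubstituted phenyl ring B at C2 and a hydroxyl at C3. It has no stereocentre, so the only stereochemical elements of the route sit in transient intermediates and vanish on aromatisation. Ring A is fully substituted: C4a bears the C4 carbonyl, C5 a hydroxyl, C6 the 3-methylbut-2-enyl (prenyl) group, C7 and C8 hydroxyls, and C8a the ring oxygen O1. The prenyl double bond, flanked by the C5 and C7 hydroxyls, cyclises to a dimethylchroman under Brønsted or strong Lewis acids and is saturated by hydrogenation, and the free 5,7,8-trihydroxy ring (O7 and O8 ortho, O5 and O8 para) is oxidised readily once it is deprotonated in air. The difficulty therefore lies in ring A and not in ring C: five different substituents must be placed without the C6/C8 ambiguity of electrophilic prenylation and without doubt about which oxygen becomes O1, and the protecting groups must later leave without strong acid or hydrogen. The strategy rests on the fact that C8a, C8, C7 and C6 (O, O, O, prenyl) are contiguous and map onto the four-carbon chain of a vinylketene, while C5 (O) and C4a (H) are the two carbons of an alkoxyalkyne. The ketene carbon then emerges as C8a carrying the only free hydroxyl, next to the only unsubstituted ring carbon.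

## Retrosynthetic reasoning

**25 from 24 from 23 (protecting groups).** The last bonds cut are the two O–Si bonds at O7 and O8 of 24, and before them the O–ethyl bond at O5 of 23. The groups were chosen backwards from the prenyl group, so that neither hydrogenolysis nor a strong Lewis acid is needed. O7 is silylated because it originates from siloxyalkyne 4, and O5 is an ethyl ether because it originates from alkyne 10. O5 lies peri to the C4 carbonyl, so a chelating Lewis acid with a soft counter-ion can remove its alkyl group alone under non-protic conditions. O8 is silylated as well, because a benzyl ether there could only be removed by methods that endanger the prenyl group. Should the O8 silyl group shift to the neighbouring free oxygen under basic conditions, the shift is reversible and only the isomer with the free hydroxyl ortho to C4a can close ring C.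

**23 from 20 (C3–O).** The oxygen at C3 is added last on ring C because the two-carbon partner 17 delivers C2 and C3 without oxygen. C3–H is the one acidic sp2 C–H of 20, next to the carbonyl. The forward step is lithiation to 21, borylation to 22 and oxidation, which must leave the prenyl alkene untouched.

**20 from 16 and 17; 16 from 15 (ring C).** Ring C is cut at C4a–C4, C4–C3 and O1–C2, and C4 is brought in by carbonylation, so the free hydroxyl of 15 and its ortho carbon are used in one operation. The handle is the C4a–I bond of 16, placed at the only unsubstituted ring carbon of 15. The forward reaction has to give six-membered closure through ynone 18 and enaminone 19 and not a five-membered aurone.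

**15 from 9 and 10 (ring A, key disconnection).** Ring A is cut at C4a–C8a, C5–C6 and C8–C8a, which gives cyclobutenone 9 (C8a, C8, C7, C6) and alkyne 10 (C5, C4a). A stepwise aromatic route would need several regiocontrolled substitutions to place the same groups. The forward cascade runs through 11, 12, 13 and 14 and must deliver the single free hydroxyl at C8a.

**9 from 4 and 7.** The four-membered ring is cut into siloxyalkyne 4 and siloxyketene 8, the latter released from acid chloride 7. The polarisation of 4 puts the prenyl-bearing carbon next to the carbonyl and the two oxygen-bearing carbons where C7 and C8 are needed.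

**4 from 1; 7 from 6 from 5.** Alkyne 4 is cut at the triple bond into ester 1 and one extra carbon (ester-to-ynolate homologation through 2 and 3, then O-silylation). Acid chloride 7 goes back to the bis-silyl derivative 6 of glycolic acid 5, which can be turned into the acid chloride without passing through the free acid.

## Alternatives that were turned down

Alternative 1: Ring C is cut at C3–C4 and O1–C8a.
- Forward: the enolate of ketone A3 would be C-acylated by the fully substituted 2-bromobenzoyl chloride A2. The enol oxygen of the resulting 1,3-diketone would then displace the bromide at C8a under monovalent copper catalysis, giving the protected flavonol A1.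
- For: the C3 oxygen arrives already in place, so no lithiation is needed. All four oxygens carry the same acetal group and fall in one mild acidic step. On both points this plan is stronger than the chosen route.
- Against: A2 is a hexasubstituted benzene that must be built by successive regiocontrolled substitutions. O- versus C-acylation of an α-alkoxy enolate is not secure. The O-arylation has to occur at a bromide flanked on both sides on an electron-rich ring.
- Comparison: the chosen route gives up the uniform protection but makes the whole of ring A in one step, with its regiochemistry fixed by mechanism.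

Alternative 2: Ring C is cut at C3–C4 only.
- Forward: in dialdehyde A5 an N-heterocyclic carbene would turn one aldehyde into an acyl anion equivalent and add it to the other. The dihydroflavonol A4 would then be dehydrogenated across C2–C3.
- For: the closure is metal-free and mild, and the C3 oxygen is formed in it. The two stereocentres of A4 do not matter.
- Against: to give A4 (ketone at C4, hydroxyl at C3) the donor must be the hindered, electron-rich aryl aldehyde. The carbene will add faster to the unhindered aliphatic aldehyde, which leads to the regioisomeric ketol or to loss of the aryloxide from the α-position. A5 also needs the same hexasubstituted ring A built linearly, and an extra oxidation follows.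
- Comparison: it is milder at ring C, but it leaves the ring A problem unsolved, which the chosen route addresses first.

Alternative 3: Ring C is cut at O1–C8a, C4a–C4 and O1–C2.
- Forward: an aryne released by fluoride from a precursor such as A7 would insert into the carboxyl C–O bond of phenylpropiolic acid A8. The resulting ortho-acyl phenoxide closes onto the alkyne to give flavone A6.
- For: three bonds of ring C form in one step, which is shorter than the chosen route on this point. The C5 alkoxy group next to the aryne directs the carboxylate oxygen to the distal carbon C8a, so the regiochemistry is right.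
- Against: A6 lacks both the C8 and the C3 oxygen. Two late oxidations on a prenylated flavone would be needed, the one at C8 on an electron-rich ring. A7 is itself a pentasubstituted arene that needs a multi-step preparation.
- Comparison: the chosen route brings in all four ring A oxygens in the key step and needs only the C3 oxidation afterwards.

Key step: step 5

## Route

Step 1
Reactants: 1 ethyl 4-methylpent-3-enoate
Product: 4 triisopropyl[(5-methylhex-4-en-1-yn-1-yl)oxy]silane, via lithium dibromoenolate 2 (not isolated), via lithium ynolate 3 (not isolated)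
Conditions: CH2Br2, lithium 2,2,6,6-tetramethylpiperidide, THF, −78 °C; LiN(SiMe3)2; n-BuLi, −78 → 0 °C; i-Pr3SiCl, −78 °C → rt
Reagents that add atoms: dibromomethane BrCBr; triisopropylsilyl chloride CC(C)[Si](Cl)(C(C)C)C(C)C
Why: Kowalski ester homologation: dibromomethyllithium adds to the ester, enolate 2 undergoes bromine–lithium exchange and 1,2-shift to ynolate 3, and the bulky chlorosilane silylates oxygen, not carbon. Carbonyl addition at −78 °C should outrun deprotonation of the allylic α-CH2.

Step 2
Reactants: 5 glycolic acid
Product: 6 triisopropylsilyl 2-[(triisopropylsilyl)oxy]acetate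
Conditions: i-Pr3SiCl (2.2 equiv), imidazole, DMF, rt
Reagents that add atoms: triisopropylsilyl chloride CC(C)[Si](Cl)(C(C)C)C(C)C
Why: Standard imidazole-mediated silylation of both the hydroxyl and the carboxyl group. The silyl ester is the form needed for the next step.

Step 3
Reactants: 6 triisopropylsilyl 2-[(triisopropylsilyl)oxy]acetate
Product: 7 2-[(triisopropylsilyl)oxy]acetyl chloride
Conditions: (COCl)2, DMF (cat.), CH2Cl2, 0 °C → rt; volatiles removed, used crude
Reagents that add atoms: oxalyl chloride O=C(Cl)C(=O)Cl
Why: Silyl esters are converted into acid chlorides by the chloroiminium reagent under neutral conditions, the silyl group leaving as the chlorosilane. No hydrogen chloride is formed, so the silyl ether survives.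

Step 4
Reactants: 4 triisopropyl[(5-methylhex-4-en-1-yn-1-yl)oxy]silane; 7 2-[(triisopropylsilyl)oxy]acetyl chloride
Product: 9 2-(3-methylbut-2-en-1-yl)-3,4-bis[(triisopropylsilyl)oxy]cyclobut-2-en-1-one (racemic), via siloxyketene 8 (not isolated)
Conditions: Et3N, CH2Cl2, 0 °C → rt, slow addition of 7
Reagents that add atoms: none
Why: Dehydrochlorination of 7 gives ketene 8, which undergoes the known [2+2] cycloaddition of ketenes with siloxyalkynes. The nucleophilic prenyl-bearing carbon of 4 bonds to the ketene carbonyl carbon, so the prenyl group ends at C2 and the two siloxy groups at C3 and C4; the C4 stereocentre is racemic and is lost in step 5.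

Step 5
Reactants: 9 2-(3-methylbut-2-en-1-yl)-3,4-bis[(triisopropylsilyl)oxy]cyclobut-2-en-1-one; 10 ethoxyacetylene
Product: 15 5-ethoxy-4-(3-methylbut-2-en-1-yl)-2,3-bis[(triisopropylsilyl)oxy]phenol, via vinylketene 11 (not isolated), via 4-vinylcyclobutenone 12 (not isolated), via dienylketene 13 (not isolated), via cyclohexadienone 14 (not isolated)
Conditions: 10 (3 equiv), toluene, sealed tube, 80 °C; excess 10 evaporated; 110 °C
Reagents that add atoms: none
Why: Heat opens 9 in a conrotatory 4π process to vinylketene 11 with the C4 siloxy donor turning outward; the ketene C=C then adds 10 in a [2+2] cycloaddition, the nucleophilic CH terminus of the ynol ether bonding to the ketene carbonyl carbon and the ethoxy-bearing carbon to the prenylated carbon, to give 4-vinylcyclobutenone 12 with the vinyl group on the sp3 carbon. A second, reversible 4π opening of 12 gives dienylketene 13, and the isomer with the two termini cis closes ring A by thermal disrotatory 6π electrocyclisation (C8–C8a), after which cyclohexadienone 14 tautomerises to the phenol. This is the Danheiser benzannulation of cyclobutenones with heteroatom-substituted alkynes, applied here to a cyclobutenone that carries oxygen at C3 and C4. The bonds C4a–C8a, C5–C6 and C8–C8a are formed and no stereocentre survives, since the quaternary carbon of 12 and the sp3 carbon of 14 both become aromatic carbons. The step needs one regiochemistry in the [2+2] event, which the polarisation of the ynol ether against the electrophilic ketene carbon secures, so that the ketene carbon becomes C8a with the only free hydroxyl and the alkyne supplies C4a–H next to C5–OEt. It also needs the ketenes to be captured by the alkyne and not by the product phenol, which the excess of 10 provides; the excess is removed before the final heating because 10 fragments above about 100 °C.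

Step 6
Reactants: 15 5-ethoxy-4-(3-methylbut-2-en-1-yl)-2,3-bis[(triisopropylsilyl)oxy]phenol
Product: 16 3-ethoxy-2-iodo-4-(3-methylbut-2-en-1-yl)-5,6-bis[(triisopropylsilyl)oxy]phenol
Conditions: N-iodosuccinimide (1.0 equiv), CH2Cl2, −40 → 0 °C, dark
Reagents that add atoms: N-iodosuccinimide O=C1CCC(=O)N1I
Why: Electrophilic aromatic iodination at the only unsubstituted ring carbon, which is ortho to the hydroxyl, ortho to the ethoxy group and para to a siloxy group. With one equivalent at low temperature this should be much faster than attack on the trisubstituted alkene, which has no free hydroxyl next to it.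

Step 7
Reactants: 16 3-ethoxy-2-iodo-4-(3-methylbut-2-en-1-yl)-5,6-bis[(triisopropylsilyl)oxy]phenol; 17 phenylacetylene
Product: 20 5-ethoxy-6-(3-methylbut-2-en-1-yl)-2-phenyl-7,8-bis[(triisopropylsilyl)oxy]-4H-chromen-4-one, via ynone 18 (not isolated), via enaminone 19 (not isolated)
Conditions: 17 (1.5 equiv), PdCl2(PPh3)2 (5 mol%), CO (10 bar), Et2NH, 80 °C
Reagents that add atoms: carbon monoxide [C-]#[O+]
Why: Known carbonylative annulation of ortho-iodophenols with terminal alkynes: oxidative addition to zerovalent palladium, CO insertion and alkynylation give ynone 18. Diethylamine adds to 18 to give enaminone 19, and the phenol displaces the amine by addition–elimination, which directs closure to the six-membered pyranone and not to an aurone.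

Step 8
Reactants: 20 5-ethoxy-6-(3-methylbut-2-en-1-yl)-2-phenyl-7,8-bis[(triisopropylsilyl)oxy]-4H-chromen-4-one
Product: 23 5-ethoxy-3-hydroxy-6-(3-methylbut-2-en-1-yl)-2-phenyl-7,8-bis[(triisopropylsilyl)oxy]-4H-chromen-4-one, via 3-lithioflavone 21 (not isolated), via boronate 22 (not isolated)
Conditions: LiN(i-Pr)2, THF, −78 °C; B(OMe)3, −78 → 0 °C; AcOH, 30% H2O2, 0 °C → rt
Reagents that add atoms: hydrogen peroxide OO
Why: Known lithiation–borylation–oxidation of flavones at C3: the amide base removes the C3–H next to the carbonyl at −78 °C, the borate traps 21, and peroxide oxidises the C–B bond of 22. Hydrogen peroxide in acetic acid at 0 °C should not epoxidise the prenyl alkene, and no free phenol is present.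

Step 9
Reactants: 23 5-ethoxy-3-hydroxy-6-(3-methylbut-2-en-1-yl)-2-phenyl-7,8-bis[(triisopropylsilyl)oxy]-4H-chromen-4-one
Product: 24 3,5-dihydroxy-6-(3-methylbut-2-en-1-yl)-2-phenyl-7,8-bis[(triisopropylsilyl)oxy]-4H-chromen-4-one
Conditions: MgI2·OEt2 (4 equiv), toluene–THF, 70 °C; aq. NH4Cl, Na2S2O3
Reagents that add atoms: none
Why: Chelation-assisted dealkylation of a peri-alkoxy ketone: magnesium bridges the C4 carbonyl oxygen and O5, and iodide removes the ethyl group by SN2; the excess of the salt allows for the equivalent bound by the 3-hydroxyl. No strong Brønsted acid is present, so the prenyl group should not cyclise onto O5 or O7, and the hindered, unchelated silyl ethers should stay.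

Step 10
Reactants: 24 3,5-dihydroxy-6-(3-methylbut-2-en-1-yl)-2-phenyl-7,8-bis[(triisopropylsilyl)oxy]-4H-chromen-4-one
Product: 25 platanetin, 3,5,7,8-tetrahydroxy-6-(3-methylbut-2-en-1-yl)-2-phenyl-4H-chromen-4-one
Conditions: Bu4NF, AcOH, THF, 0 °C → rt, argon; aq. NaH2PO4 work-up
Reagents that add atoms: none
Why: Fluoride cleaves both aryl silyl ethers. Acetic acid keeps the liberated phenols protonated, which protects the 5,7,8-trihydroxy ring from air oxidation, and it is too weak to cyclise the prenyl group.

## Compound list

1 | ethyl 4-methylpent-3-enoate | CCOC(=O)CC=C(C)C | starting material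
2 | lithium 1,1-dibromo-5-methylhexa-1,4-dien-2-olate | [Li+].[O-]C(CC=C(C)C)=C(Br)Br | intermediate
3 | lithium 5-methylhex-4-en-1-yn-1-olate | [Li+].[O-]C#CCC=C(C)C | intermediate
4 | triisopropyl[(5-methylhex-4-en-1-yn-1-yl)oxy]silane | CC(C)=CCC#CO[Si](C(C)C)(C(C)C)C(C)C | intermediate
5 | glycolic acid | OCC(=O)O | starting material
6 | triisopropylsilyl 2-[(triisopropylsilyl)oxy]acetate | CC(C)[Si](C(C)C)(C(C)C)OCC(=O)O[Si](C(C)C)(C(C)C)C(C)C | intermediate
7 | 2-[(triisopropylsilyl)oxy]acetyl chloride | O=C(Cl)CO[Si](C(C)C)(C(C)C)C(C)C | intermediate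
8 | 2-[(triisopropylsilyl)oxy]ethen-1-one (siloxyketene) | O=C=CO[Si](C(C)C)(C(C)C)C(C)C | intermediate
9 | 2-(3-methylbut-2-en-1-yl)-3,4-bis[(triisopropylsilyl)oxy]cyclobut-2-en-1-one (racemic) | O=C1C(CC=C(C)C)=C(O[Si](C(C)C)(C(C)C)C(C)C)C1O[Si](C(C)C)(C(C)C)C(C)C | intermediate
10 | ethoxyacetylene | C#COCC | starting material
11 | (3Z)-2-(3-methylbut-2-en-1-yl)-3,4-bis[(triisopropylsilyl)oxy]buta-1,3-dien-1-one | O=C=C(CC=C(C)C)/C(O[Si](C(C)C)(C(C)C)C(C)C)=C/O[Si](C(C)C)(C(C)C)C(C)C | intermediate
12 | 4-{(Z)-1,2-bis[(triisopropylsilyl)oxy]ethenyl}-3-ethoxy-4-(3-methylbut-2-en-1-yl)cyclobut-2-en-1-one (racemic) | O=C1C=C(OCC)C1(CC=C(C)C)/C(O[Si](C(C)C)(C(C)C)C(C)C)=C/O[Si](C(C)C)(C(C)C)C(C)C | intermediate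
13 | (3E,5Z)-3-ethoxy-4-(3-methylbut-2-en-1-yl)-5,6-bis[(triisopropylsilyl)oxy]hexa-1,3,5-trien-1-one | O=C=C/C(OCC)=C(CC=C(C)C)\C(O[Si](C(C)C)(C(C)C)C(C)C)=C\O[Si](C(C)C)(C(C)C)C(C)C | intermediate
14 | 3-ethoxy-4-(3-methylbut-2-en-1-yl)-5,6-bis[(triisopropylsilyl)oxy]cyclohexa-2,4-dien-1-one (racemic) | O=C1C=C(OCC)C(CC=C(C)C)=C(O[Si](C(C)C)(C(C)C)C(C)C)C1O[Si](C(C)C)(C(C)C)C(C)C | intermediate
15 | 5-ethoxy-4-(3-methylbut-2-en-1-yl)-2,3-bis[(triisopropylsilyl)oxy]phenol | Oc1cc(OCC)c(CC=C(C)C)c(O[Si](C(C)C)(C(C)C)C(C)C)c1O[Si](C(C)C)(C(C)C)C(C)C | intermediate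
16 | 3-ethoxy-2-iodo-4-(3-methylbut-2-en-1-yl)-5,6-bis[(triisopropylsilyl)oxy]phenol | Oc1c(I)c(OCC)c(CC=C(C)C)c(O[Si](C(C)C)(C(C)C)C(C)C)c1O[Si](C(C)C)(C(C)C)C(C)C | intermediate
17 | phenylacetylene | C#Cc1ccccc1 | starting material
18 | 1-[6-ethoxy-2-hydroxy-5-(3-methylbut-2-en-1-yl)-3,4-bis[(triisopropylsilyl)oxy]phenyl]-3-phenylprop-2-yn-1-one | O=C(C#Cc1ccccc1)c1c(O)c(O[Si](C(C)C)(C(C)C)C(C)C)c(O[Si](C(C)C)(C(C)C)C(C)C)c(CC=C(C)C)c1OCC | intermediate
19 | 3-(diethylamino)-1-[6-ethoxy-2-hydroxy-5-(3-methylbut-2-en-1-yl)-3,4-bis[(triisopropylsilyl)oxy]phenyl]-3-phenylprop-2-en-1-one (alkene geometry not controlled) | O=C(C=C(N(CC)CC)c1ccccc1)c1c(O)c(O[Si](C(C)C)(C(C)C)C(C)C)c(O[Si](C(C)C)(C(C)C)C(C)C)c(CC=C(C)C)c1OCC | intermediate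
20 | 5-ethoxy-6-(3-methylbut-2-en-1-yl)-2-phenyl-7,8-bis[(triisopropylsilyl)oxy]-4H-chromen-4-one | CC(C)=CCc1c(O[Si](C(C)C)(C(C)C)C(C)C)c(O[Si](C(C)C)(C(C)C)C(C)C)c2oc(-c3ccccc3)cc(=O)c2c1OCC | intermediate
21 | [5-ethoxy-6-(3-methylbut-2-en-1-yl)-4-oxo-2-phenyl-7,8-bis[(triisopropylsilyl)oxy]-4H-chromen-3-yl]lithium | CC(C)=CCc1c(O[Si](C(C)C)(C(C)C)C(C)C)c(O[Si](C(C)C)(C(C)C)C(C)C)c2oc(-c3ccccc3)c([Li])c(=O)c2c1OCC | intermediate
22 | dimethyl [5-ethoxy-6-(3-methylbut-2-en-1-yl)-4-oxo-2-phenyl-7,8-bis[(triisopropylsilyl)oxy]-4H-chromen-3-yl]boronate | CC(C)=CCc1c(O[Si](C(C)C)(C(C)C)C(C)C)c(O[Si](C(C)C)(C(C)C)C(C)C)c2oc(-c3ccccc3)c(B(OC)OC)c(=O)c2c1OCC | intermediate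
23 | 5-ethoxy-3-hydroxy-6-(3-methylbut-2-en-1-yl)-2-phenyl-7,8-bis[(triisopropylsilyl)oxy]-4H-chromen-4-one | CC(C)=CCc1c(O[Si](C(C)C)(C(C)C)C(C)C)c(O[Si](C(C)C)(C(C)C)C(C)C)c2oc(-c3ccccc3)c(O)c(=O)c2c1OCC | intermediate
24 | 3,5-dihydroxy-6-(3-methylbut-2-en-1-yl)-2-phenyl-7,8-bis[(triisopropylsilyl)oxy]-4H-chromen-4-one | CC(C)=CCc1c(O[Si](C(C)C)(C(C)C)C(C)C)c(O[Si](C(C)C)(C(C)C)C(C)C)c2oc(-c3ccccc3)c(O)c(=O)c2c1O | intermediate
25 | platanetin, 3,5,7,8-tetrahydroxy-6-(3-methylbut-2-en-1-yl)-2-phenyl-4H-chromen-4-one | CC(C)=CCc1c(O)c(O)c2oc(-c3ccccc3)c(O)c(=O)c2c1O | target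

## Step count and least certain steps

Total step count: 10. Longest linear sequence: 9 steps (from 5 through steps 2, 3, 4, 5, 6, 7, 8, 9 and 10).

**Step 5 (key step).**
- Risk: ring opening of the vinylogous-ester cyclobutenone may be slow, and capture of the oxygen-rich vinylketene sluggish. Thermal breakdown of the alkyne and acylation of the product phenol by ketene species could then compete.
- Fallback (from 9, back at 15): the first ring opening is triggered by light instead of heat. UV irradiation of 9 with 10 in toluene at room temperature should carry the sequence as far as 12. The excess of 10 is then evaporated and 12 alone is heated to 110 °C, where it opens to 13 and closes through 14 to 15. The alkyne is thus never exposed to the hot stage. No compound outside the compound list is made (F0).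

**Step 1.**
- Risk: deprotonation of the doubly activated α-CH2 by the carbenoid or the amide bases may compete with carbonyl addition, with migration of the double bond into conjugation.
- Fallback (from 1, back at 3): the triple bond is built first and oxidised afterwards. 4-Methylpent-3-enal F1 is obtained from 1 by reduction with i-Bu2AlH in CH2Cl2 at −78 °C. 1,1-Dibromo-5-methylhexa-1,4-diene F2 follows from F1 by dibromo-olefination with CBr4 and PPh3 at 0 °C. Treatment of F2 with n-BuLi (2 equiv) in THF at −78 °C gives (5-methylhex-4-en-1-yn-1-yl)lithium F3 by bromine–lithium exchange, 1,2-hydrogen shift and deprotonation. Oxidation of F3 with t-BuOOLi gives ynolate 3, which is silylated as in the main route to give 4.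

**Step 7.**
- Risk: slow oxidative addition at the electron-rich iodide flanked on both sides; direct alkynylation without CO uptake followed by five-membered ring closure; loss or migration of a silyl group in the hot amine.
- Fallback (from 15, back at 18): the acyl carbon is introduced without palladium. 6-Ethoxy-2-hydroxy-5-(3-methylbut-2-en-1-yl)-3,4-bis[(triisopropylsilyl)oxy]benzaldehyde F4 is made from 15 by magnesium-mediated ortho-formylation (MgCl2, Et3N, paraformaldehyde, MeCN, reflux). Deprotonation of 17 with n-BuLi in THF at −78 °C gives (phenylethynyl)lithium F5 for the next operation. Addition of F5 (2.2 equiv, the first equivalent being consumed by the phenol) to F4 gives racemic 1-[6-ethoxy-2-hydroxy-5-(3-methylbut-2-en-1-yl)-3,4-bis[(triisopropylsilyl)oxy]phenyl]-3-phenylprop-2-yn-1-ol F6 after aqueous work-up. MnO2 in CH2Cl2 oxidises F6 to ynone 18, which Et2NH closes through 19 to 20.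

**Step 8.**
- Risk: incomplete lithiation, or fragmentation of the 3-lithio species by β-elimination of the ring oxygen before it is trapped; slow epoxidation of the prenyl alkene if the oxidation is left too long.
- Fallback (from 20, back at 23): the oxygen is introduced through an enolate. Conjugate reduction of 20 with LiBH(s-Bu)3 in THF at −78 °C and trapping of the enolate with 2-(phenylsulfonyl)-3-phenyloxaziridine should give (2R*,3R*)-5-ethoxy-3-hydroxy-6-(3-methylbut-2-en-1-yl)-2-phenyl-7,8-bis[(triisopropylsilyl)oxy]chroman-4-one F7 as the racemic trans isomer, the oxidant approaching anti to the C2 phenyl group. Dess–Martin periodinane then oxidises the secondary alcohol of F7 to a C3 ketone, which is the keto tautomer of 23 and enolises to it.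

**Step 9.**
- Risk: substitution at the ethyl group is slower than at a methyl group, so forcing conditions may cause partial loss of silyl groups or acid-induced cyclisation of the prenyl group.
- Fallback (from 9, back at 24): a methyl ether, which is cleaved faster in the SN2 event, is carried at O5 in place of the ethyl ether. Methoxyacetylene F8 is prepared from commercial chloroacetaldehyde dimethyl acetal with NaNH2 in liquid NH3 and takes the place of 10. Benzannulation of 9 with F8 under the conditions of the key step should give 5-methoxy-4-(3-methylbut-2-en-1-yl)-2,3-bis[(triisopropylsilyl)oxy]phenol F9 in the same way. Iodination of F9 with N-iodosuccinimide gives 2-iodo-3-methoxy-4-(3-methylbut-2-en-1-yl)-5,6-bis[(triisopropylsilyl)oxy]phenol F10 as the annulation substrate. Carbonylative annulation of F10 with 17 gives 5-methoxy-6-(3-methylbut-2-en-1-yl)-2-phenyl-7,8-bis[(triisopropylsilyl)oxy]-4H-chromen-4-one F11 under the palladium conditions of the main route. 3-Hydroxy-5-methoxy-6-(3-methylbut-2-en-1-yl)-2-phenyl-7,8-bis[(triisopropylsilyl)oxy]-4H-chromen-4-one F12 follows from F11 by lithiation, borylation and oxidation. MgI2·OEt2 in THF at 60 °C demethylates F12 to 24.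

## Further compounds

F0 | step 5 | none | none
F1 | step 1 | 4-methylpent-3-enal | CC(C)=CCC=O
F2 | step 1 | 1,1-dibromo-5-methylhexa-1,4-diene | CC(C)=CCC=C(Br)Br
F3 | step 1 | (5-methylhex-4-en-1-yn-1-yl)lithium | [Li]C#CCC=C(C)C
F4 | step 7 | 6-ethoxy-2-hydroxy-5-(3-methylbut-2-en-1-yl)-3,4-bis[(triisopropylsilyl)oxy]benzaldehyde | O=Cc1c(O)c(O[Si](C(C)C)(C(C)C)C(C)C)c(O[Si](C(C)C)(C(C)C)C(C)C)c(CC=C(C)C)c1OCC
F5 | step 7 | (phenylethynyl)lithium | [Li]C#Cc1ccccc1
F6 | step 7 | 1-[6-ethoxy-2-hydroxy-5-(3-methylbut-2-en-1-yl)-3,4-bis[(triisopropylsilyl)oxy]phenyl]-3-phenylprop-2-yn-1-ol (racemic) | OC(C#Cc1ccccc1)c1c(O)c(O[Si](C(C)C)(C(C)C)C(C)C)c(O[Si](C(C)C)(C(C)C)C(C)C)c(CC=C(C)C)c1OCC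
F7 | step 8 | (2R*,3R*)-5-ethoxy-3-hydroxy-6-(3-methylbut-2-en-1-yl)-2-phenyl-7,8-bis[(triisopropylsilyl)oxy]chroman-4-one (racemic, trans; one enantiomer drawn) | c1ccccc1[C@@H]2[C@H](C(=O)c3c(OCC)c(CC=C(C)C)c(O[Si](C(C)C)(C(C)C)C(C)C)c(O[Si](C(C)C)(C(C)C)C(C)C)c3O2)O
F8 | step 9 | methoxyacetylene | C#COC
F9 | step 9 | 5-methoxy-4-(3-methylbut-2-en-1-yl)-2,3-bis[(triisopropylsilyl)oxy]phenol | Oc1cc(OC)c(CC=C(C)C)c(O[Si](C(C)C)(C(C)C)C(C)C)c1O[Si](C(C)C)(C(C)C)C(C)C
F10 | step 9 | 2-iodo-3-methoxy-4-(3-methylbut-2-en-1-yl)-5,6-bis[(triisopropylsilyl)oxy]phenol | Oc1c(I)c(OC)c(CC=C(C)C)c(O[Si](C(C)C)(C(C)C)C(C)C)c1O[Si](C(C)C)(C(C)C)C(C)C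
F11 | step 9 | 5-methoxy-6-(3-methylbut-2-en-1-yl)-2-phenyl-7,8-bis[(triisopropylsilyl)oxy]-4H-chromen-4-one | CC(C)=CCc1c(O[Si](C(C)C)(C(C)C)C(C)C)c(O[Si](C(C)C)(C(C)C)C(C)C)c2oc(-c3ccccc3)cc(=O)c2c1OC
F12 | step 9 | 3-hydroxy-5-methoxy-6-(3-methylbut-2-en-1-yl)-2-phenyl-7,8-bis[(triisopropylsilyl)oxy]-4H-chromen-4-one | CC(C)=CCc1c(O[Si](C(C)C)(C(C)C)C(C)C)c(O[Si](C(C)C)(C(C)C)C(C)C)c2oc(-c3ccccc3)c(O)c(=O)c2c1OC
A1 | alternative 1 | 3,5,7,8-tetrakis(methoxymethoxy)-6-(3-methylbut-2-en-1-yl)-2-phenyl-4H-chromen-4-one | CC(C)=CCc1c(OCOC)c(OCOC)c2oc(-c3ccccc3)c(OCOC)c(=O)c2c1OCOC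
A2 | alternative 1 | 2-bromo-3,4,6-tris(methoxymethoxy)-5-(3-methylbut-2-en-1-yl)benzoyl chloride | O=C(Cl)c1c(Br)c(OCOC)c(OCOC)c(CC=C(C)C)c1OCOC
A3 | alternative 1 | 2-(methoxymethoxy)-1-phenylethan-1-one | O=C(COCOC)c1ccccc1
A4 | alternative 2 | 3-hydroxy-5,7,8-tris(methoxymethoxy)-6-(3-methylbut-2-en-1-yl)-2-phenylchroman-4-one (racemic mixture of diastereomers) | CC(C)=CCc1c(OCOC)c(OCOC)c2OC(c3ccccc3)C(O)C(=O)c2c1OCOC
A5 | alternative 2 | 2-[2-formyl-3,5,6-tris(methoxymethoxy)-4-(3-methylbut-2-en-1-yl)phenoxy]-2-phenylacetaldehyde (racemic) | O=CC(Oc1c(C=O)c(OCOC)c(CC=C(C)C)c(OCOC)c1OCOC)c1ccccc1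
A6 | alternative 3 | 5,7-bis(methoxymethoxy)-6-(3-methylbut-2-en-1-yl)-2-phenyl-4H-chromen-4-one | CC(C)=CCc1c(OCOC)cc2oc(-c3ccccc3)cc(=O)c2c1OCOC
A7 | alternative 3 | 3,5-bis(methoxymethoxy)-4-(3-methylbut-2-en-1-yl)-2-(trimethylsilyl)phenyl trifluoromethanesulfonate | CC(C)=CCc1c(OCOC)cc(OS(=O)(=O)C(F)(F)F)c([Si](C)(C)C)c1OCOC
A8 | alternative 3 | phenylpropiolic acid | OC(=O)C#Cc1ccccc1
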